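Ring B is built last, on a finished chromone, and is not imported as a tetraoxygenated benzene. The feature exploited is the para oxygen pair of ring B (O on C2' and O on C5') enclosing the methoxy carbons C3' and C4', with the C1'–C6'H edge bonded to chromone C2. A Dötz benzannulation of the alkenyl Fischer carbene (CO)5Cr=C(OMe)C(OMe)=CH(OMe), one CO ligand and a 5-O-benzyl-2-ethynylchromone forms C5'–C6', C1'–C2' and C2'–C3' in one operation. It delivers ring B as the 2'-phenol with every substituent in place. O-Methylation and hydrogenolysis then give the flavone.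

Key step: step 8

Remarks on the chemistry (assumptions):
- 1,2-Dimethoxyethene is carried as its Z isomer, the more stable geometry of 1,2-dialkoxyethenes. Any E isomer would converge on the same ring B, because the alkene geometry is lost on aromatisation.
- In the SMILES of chromium compounds each CO ligand is written as =C=O on the metal. The η6 bond between ring B and Cr(CO)3 is written as a dot.
- O5 is kept as a benzyl ether from the first step, so that only the new 2'-OH is free when it has to be methylated.

Step 1
Reactants: 1 2',6'-dihydroxy-4'-methoxyacetophenone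
Product: 2 1-[2-(benzyloxy)-6-hydroxy-4-methoxyphenyl]ethan-1-one
Conditions: BnBr (1.05 equiv), K2CO3, acetone, reflux
Reagents that add atoms: benzyl bromide, BrCc1ccccc1
Why: Williamson etherification of a symmetric diol, in which the second phenol stays hydrogen-bonded to the acetyl carbonyl after the first alkylation and is far less nucleophilic, so the mono-ether is expected.

Step 2
Reactants: 2 1-[2-(benzyloxy)-6-hydroxy-4-methoxyphenyl]ethan-1-one; 3 diethyl oxalate
Product: 5 ethyl 5-(benzyloxy)-7-methoxy-4-oxo-4H-chromene-2-carboxylate, via ethyl 4-aryl-2,4-dioxobutanoate 4 (not isolated)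
Conditions: NaOEt, EtOH, reflux; then conc. HCl, EtOH, reflux
Reagents that add atoms: none
Why: Crossed Claisen condensation of the acetophenone enolate with non-enolisable diethyl oxalate, followed by acid-catalysed cyclodehydration of the phenol onto the 2-keto group, is the standard entry to chromone-2-carboxylates.

Step 3
Reactants: 5 ethyl 5-(benzyloxy)-7-methoxy-4-oxo-4H-chromene-2-carboxylate
Product: 6 5-(benzyloxy)-2-(hydroxymethyl)-7-methoxy-4H-chromen-4-one
Conditions: NaBH4, MeOH/THF, 0 °C
Reagents that add atoms: none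
Why: Chemoselective hydride reduction, since the ester on the electron-poor C2 of the pyranone is unusually electrophilic whereas the C4 carbonyl is a vinylogous ester and should be left alone at 0 °C.

Step 4
Reactants: 6 5-(benzyloxy)-2-(hydroxymethyl)-7-methoxy-4H-chromen-4-one
Product: 7 5-(benzyloxy)-7-methoxy-4-oxo-4H-chromene-2-carbaldehyde
Conditions: Dess–Martin periodinane, CH2Cl2, rt
Reagents that add atoms: none
Why: Dess–Martin oxidation of a primary allylic-type alcohol stops at the aldehyde under neutral anhydrous conditions that the pyranone and the benzyl ether tolerate.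

Step 5
Reactants: 7 5-(benzyloxy)-7-methoxy-4-oxo-4H-chromene-2-carbaldehyde
Product: 8 5-(benzyloxy)-2-ethynyl-7-methoxy-4H-chromen-4-one
Conditions: dimethyl (1-diazo-2-oxopropyl)phosphonate, K2CO3, MeOH/THF, 0 °C → rt
Reagents that add atoms: dimethyl (1-diazo-2-oxopropyl)phosphonate, COP(=O)(OC)C(=[N+]=[N-])C(C)=O
Why: Seyferth–Gilbert homologation in the Ohira–Bestmann variant, in which the diazomethylphosphonate anion generated in situ adds to the non-enolisable aldehyde, and olefination followed by loss of N2 with a 1,2-hydride shift gives the terminal alkyne.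

Step 6
Reactants: 9 1,1,2-trimethoxyethane
Product: 10 (Z)-1,2-dimethoxyethene
Conditions: TMSOTf, i-Pr2NEt, CH2Cl2, −20 °C → rt; fractional distillation
Reagents that add atoms: none
Why: Silyl-triflate-mediated elimination of methanol from a dimethyl acetal (oxocarbenium formation, then deprotonation by the hindered amine) is a general enol ether synthesis, and the Z geometry is the thermodynamically preferred one for 1,2-dialkoxyethenes.

Step 7
Reactants: 10 (Z)-1,2-dimethoxyethene; 11 Cr(CO)6
Product: 14 pentacarbonyl[(Z)-1,2,3-trimethoxyprop-2-en-1-ylidene]chromium (CO)5Cr=C(OMe)C(OMe)=CH(OMe), via (Z)-(1,2-dimethoxyethenyl)lithium 12 (not isolated), via Li[(CO)5Cr=C(O)C(OMe)=CH(OMe)] 13 (not isolated)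
Conditions: t-BuLi, THF, −78 °C; Cr(CO)6, THF, −78 → 0 °C; then Me3OBF4, CH2Cl2, 0 °C
Reagents that add atoms: trimethyloxonium tetrafluoroborate, C[O+](C)C.F[B-](F)(F)F
Why: Fischer carbene synthesis, in which α-lithiation of the enol ether (the reactivity known for 1,4-dioxene and methyl vinyl ether), addition of the organolithium to a CO ligand and hard O-methylation of the acylchromate with Meerwein salt should give the complex with the alkene geometry retained.

Step 8
Reactants: 14 pentacarbonyl[(Z)-1,2,3-trimethoxyprop-2-en-1-ylidene]chromium; 8 5-(benzyloxy)-2-ethynyl-7-methoxy-4H-chromen-4-one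
Product: 16 5-(benzyloxy)-2-(2-hydroxy-3,4,5-trimethoxyphenyl)-7-methoxy-4H-chromen-4-one, via Cr(CO)3 complex of the phenol 15 (not isolated)
Conditions: THF, 55 °C, Ar; then air, MeCN, rt
Reagents that add atoms: none
Why: Dötz benzannulation: thermal loss of a cis CO from 14 allows the alkyne of 8 to coordinate and insert into the Cr=C bond with its unsubstituted carbon bonding to the carbene carbon (C5'–C6'), CO insertion into the resulting vinylcarbene forms a chromium-bound dienylketene (C1'–C2'), and attack of the ketene carbon on the methoxy-bearing vinyl terminus (C2'–C3') followed by enolisation gives the phenol as its Cr(CO)3 complex 15, from which air releases 16. The closest known reaction type is the benzannulation of alkenyl(methoxy)carbene complexes of zerovalent chromium, α-alkoxyalkenyl ones included, with terminal and conjugated alkynes. Ring B closes by a thermal 6π-electrocyclisation of the dienylketene on the metal template, and no stereocentre is created. The step needs regioselective alkyne insertion, secured by the alkyne being terminal, so that the bulky chromon-2-yl group sits next to the CO-derived carbon and away from the carbene methoxy group, which places the chromone at C1' between C2'–OH and C6'–H. It also needs phenol formation to win over cyclopentannulation and furan formation, which is favoured by an alkenyl (not aryl) carbene, by chromium as the metal and by THF as solvent, while the hydrogen on the vinyl terminus permits the final tautomerisation; a cerium oxidant such as (NH4)2Ce(NO3)6 is avoided in the work-up so that the para-methoxyphenol is not oxidised to a quinone.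

Step 9
Reactants: 16 5-(benzyloxy)-2-(2-hydroxy-3,4,5-trimethoxyphenyl)-7-methoxy-4H-chromen-4-one
Product: 17 5-(benzyloxy)-7-methoxy-2-(2,3,4,5-tetramethoxyphenyl)-4H-chromen-4-one
Conditions: MeI, K2CO3, acetone, reflux
Reagents that add atoms: iodomethane, CI
Why: Williamson O-methylation of the 2'-phenol, the only acidic OH in the molecule because O5 is benzylated.

Step 10
Reactants: 17 5-(benzyloxy)-7-methoxy-2-(2,3,4,5-tetramethoxyphenyl)-4H-chromen-4-one
Product: 18 5-hydroxy-7-methoxy-2-(2,3,4,5-tetramethoxyphenyl)-4H-chromen-4-one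
Conditions: H2 (1 atm), 10% Pd/C, EtOAc/MeOH, rt
Reagents that add atoms: none
Why: Catalytic hydrogenolysis of the benzyl aryl ether, under which the C2=C3 bond of a flavone and the aryl methyl ethers are expected to be inert and the freed 5-OH is held by a hydrogen bond to the C4 carbonyl.

Compound list

1 | 2',6'-dihydroxy-4'-methoxyacetophenone | CC(=O)c1c(O)cc(OC)cc1O | starting material
2 | 1-[2-(benzyloxy)-6-hydroxy-4-methoxyphenyl]ethan-1-one | CC(=O)c1c(O)cc(OC)cc1OCc1ccccc1 | intermediate
3 | diethyl oxalate | CCOC(=O)C(=O)OCC | starting material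
4 | ethyl 4-[2-(benzyloxy)-6-hydroxy-4-methoxyphenyl]-2,4-dioxobutanoate | CCOC(=O)C(=O)CC(=O)c1c(O)cc(OC)cc1OCc1ccccc1 | intermediate (not isolated)
5 | ethyl 5-(benzyloxy)-7-methoxy-4-oxo-4H-chromene-2-carboxylate | CCOC(=O)c1cc(=O)c2c(OCc3ccccc3)cc(OC)cc2o1 | intermediate
6 | 5-(benzyloxy)-2-(hydroxymethyl)-7-methoxy-4H-chromen-4-one | OCc1cc(=O)c2c(OCc3ccccc3)cc(OC)cc2o1 | intermediate
7 | 5-(benzyloxy)-7-methoxy-4-oxo-4H-chromene-2-carbaldehyde | O=Cc1cc(=O)c2c(OCc3ccccc3)cc(OC)cc2o1 | intermediate
8 | 5-(benzyloxy)-2-ethynyl-7-methoxy-4H-chromen-4-one | C#Cc1cc(=O)c2c(OCc3ccccc3)cc(OC)cc2o1 | intermediate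
9 | 1,1,2-trimethoxyethane | COCC(OC)OC | starting material
10 | (Z)-1,2-dimethoxyethene | CO/C=C\OC | intermediate
11 | Cr(CO)6 | O=C=[Cr](=C=O)(=C=O)(=C=O)(=C=O)=C=O | starting material
12 | (Z)-(1,2-dimethoxyethenyl)lithium | CO/C=C(\OC)[Li] | intermediate (not isolated)
13 | Li[(CO)5Cr=C(O)C(OMe)=CH(OMe)], lithium pentacarbonyl[(Z)-2,3-dimethoxy-1-oxidoprop-2-en-1-ylidene]chromate | [Li+].CO/C=C(\OC)C([O-])=[Cr](=C=O)(=C=O)(=C=O)(=C=O)=C=O | intermediate (not isolated)
14 | pentacarbonyl[(Z)-1,2,3-trimethoxyprop-2-en-1-ylidene]chromium | CO/C=C(\OC)C(OC)=[Cr](=C=O)(=C=O)(=C=O)(=C=O)=C=O | intermediate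
15 | tricarbonylchromium complex of 16, Cr(CO)3 bound η6 to ring B | COc1cc(OCc2ccccc2)c2c(=O)cc(-c3cc(OC)c(OC)c(OC)c3O)oc2c1.O=C=[Cr](=C=O)=C=O | intermediate (not isolated)
16 | 5-(benzyloxy)-2-(2-hydroxy-3,4,5-trimethoxyphenyl)-7-methoxy-4H-chromen-4-one | COc1cc(OCc2ccccc2)c2c(=O)cc(-c3cc(OC)c(OC)c(OC)c3O)oc2c1 | intermediate
17 | 5-(benzyloxy)-7-methoxy-2-(2,3,4,5-tetramethoxyphenyl)-4H-chromen-4-one | COc1cc(OCc2ccccc2)c2c(=O)cc(-c3cc(OC)c(OC)c(OC)c3OC)oc2c1 | intermediate
18 | 5-hydroxy-7-methoxy-2-(2,3,4,5-tetramethoxyphenyl)-4H-chromen-4-one | COc1cc(O)c2c(=O)cc(-c3cc(OC)c(OC)c(OC)c3OC)oc2c1 | target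

Total step count: 10.
Longest linear sequence: 8 steps (steps 1, 2, 3, 4, 5, 8, 9, 10); the carbene arm (steps 6 and 7) joins at step 8.

Steps most likely to fail

Step 8. After alkyne insertion, CO insertion may lag and divert the vinylcarbene to cyclopentannulation or furan formation. Alternatively the push-pull stabilised carbene may lose CO too slowly, so that the electron-poor alkyne oligomerises on chromium. The fallback sets out from 2 and comes back at 17; ring B would be brought in preformed by classical flavone chemistry. Claisen–Schmidt condensation of 2 with commercial 2,3,4,5-tetramethoxybenzaldehyde (KOH, EtOH, rt) should give the 2'-hydroxychalcone (E)-1-[2-(benzyloxy)-6-hydroxy-4-methoxyphenyl]-3-(2,3,4,5-tetramethoxyphenyl)prop-2-en-1-one F1. Oxidative cyclisation of F1 (cat. I2, DMSO, 120 °C) should then give flavone 17, which re-enters at step 10.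

Step 7. In organolithium 12 the lithium is anti to the β-methoxy group, so LiOMe may be eliminated before the reagent is trapped by Cr(CO)6. The electron-rich acylchromate may also decompose during alkylation. The fallback sets out from 11 and comes back at 14; the acyl carbon would be delivered as an acid chloride to a pentacarbonylchromate dianion, so no vinyllithium is needed. Cr(CO)6 11 would be reduced with NaC10H8 (sodium naphthalenide) in THF at −78 °C to disodium pentacarbonylchromate Na2Cr(CO)5 F2. Separately, commercial methyl methoxyacetate would be formylated (methyl formate, NaOMe, Et2O) to methyl 2-methoxy-3-oxopropanoate F3, handled as its sodium enolate. O-Methylation (Me2SO4, DMF) should give methyl (Z)-2,3-dimethoxyprop-2-enoate F4, saponification (LiOH, THF/H2O) the acid (Z)-2,3-dimethoxyprop-2-enoic acid F5, and (COCl)2 with cat. DMF the chloride (Z)-2,3-dimethoxyprop-2-enoyl chloride F6. Acylation of F2 with F6 (THF, −78 °C) should give the sodium acylchromate Na[(CO)5Cr=C(O)C(OMe)=CH(OMe)] F7, and O-methylation with Me3OBF4 (CH2Cl2, 0 °C) would give 14.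

Step 5. Methoxide may add to C2 of the pyranone or to the conjugated alkyne once it has formed, which would lead to ring opening or incorporation of solvent. The fallback sets out from 7 and comes back at 8 by an olefination and elimination sequence that is free of alkoxide. Corey–Fuchs-type dibromo-olefination of 7 (CBr4, PPh3, CH2Cl2, 0 °C) should give 5-(benzyloxy)-2-(2,2-dibromoethenyl)-7-methoxy-4H-chromen-4-one F8. Selective hydrogenolysis of the bromine trans to the chromone (Bu3SnH, cat. Pd(PPh3)4, toluene, rt) should give 5-(benzyloxy)-2-[(Z)-2-bromoethenyl]-7-methoxy-4H-chromen-4-one F9. Anti elimination of HBr from F9 (TBAF, DMF, rt) would then give 8.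

Further compounds

F1 | step 8 | (E)-1-[2-(benzyloxy)-6-hydroxy-4-methoxyphenyl]-3-(2,3,4,5-tetramethoxyphenyl)prop-2-en-1-one | COc1cc(O)c(C(=O)/C=C/c2cc(OC)c(OC)c(OC)c2OC)c(OCc2ccccc2)c1
F2 | step 7 | disodium pentacarbonylchromate Na2Cr(CO)5 | [Na+].[Na+].O=C=[Cr-2](=C=O)(=C=O)(=C=O)=C=O
F3 | step 7 | methyl 2-methoxy-3-oxopropanoate (handled as its sodium enolate) | COC(=O)C(OC)C=O
F4 | step 7 | methyl (Z)-2,3-dimethoxyprop-2-enoate | CO/C=C(\OC)C(=O)OC
F5 | step 7 | (Z)-2,3-dimethoxyprop-2-enoic acid | CO/C=C(\OC)C(=O)O
F6 | step 7 | (Z)-2,3-dimethoxyprop-2-enoyl chloride | CO/C=C(\OC)C(=O)Cl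
F7 | step 7 | Na[(CO)5Cr=C(O)C(OMe)=CH(OMe)], sodium pentacarbonyl[(Z)-2,3-dimethoxy-1-oxidoprop-2-en-1-ylidene]chromate | [Na+].CO/C=C(\OC)C([O-])=[Cr](=C=O)(=C=O)(=C=O)(=C=O)=C=O
F8 | step 5 | 5-(benzyloxy)-2-(2,2-dibromoethenyl)-7-methoxy-4H-chromen-4-one | BrC(Br)=Cc1cc(=O)c2c(OCc3ccccc3)cc(OC)cc2o1
F9 | step 5 | 5-(benzyloxy)-2-[(Z)-2-bromoethenyl]-7-methoxy-4H-chromen-4-one | Br/C=C\c1cc(=O)c2c(OCc3ccccc3)cc(OC)cc2o1
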